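## Retrosynthetic overview (listed from starting materials to target; read upward for the disconnections)

1. Only ring construction, done first: double Friedel–Crafts acylation of 1,4-dimethoxybenzene (1) with maleic anhydride (2) fuses the quinone ring and gives naphthazarin (3), a symmetric core with four equivalent C–H positions.
2. Side-chain C6 unit: 4-methylpent-3-en-1-ol (4) is oxidised to 4-methylpent-3-enal (5).
3. Key disconnection, C2–C1′: protecting-group-free, desymmetrising reductive hydroxyalkylation of 3 with 5, via the dearomatised leuco-diketone 6, gives the racemic carbinol 7.
4. Last disconnection, ester C–O: isobutyric anhydride (8) with a chiral acyl-transfer catalyst installs the ester and selects the (S)-enantiomer in the same step, giving target 9.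

**Assumption:** Compounds 4 and 8 and both enantiomers of benzotetramisole (BTM) are taken as catalogue items. The sense of the final enantioselective acylation is assigned from the Birman model, recalled rather than checked: (R)-BTM esterifies (R)-1-aryl carbinols, so (S)-BTM should give the (S)-ester.

## Route

**Step 1**
Reactants: 1 (1,4-dimethoxybenzene); 2 (maleic anhydride)
Product: 3, naphthazarin (5,8-dihydroxynaphthalene-1,4-dione)
Conditions: AlCl3–NaCl melt, 180–220 °C, a few min; then aq. HCl, reflux; sublimation or Soxhlet purification
Reagents that add atoms: none
Why: Double Friedel–Crafts acylation ortho to both oxygens (Zahn–Ochwat naphthazarin synthesis), in which 2 supplies C1–C4 and both quinone oxygens, AlCl3 cleaves the methyl ethers in the melt and acid hydrolysis frees the chelated dihydroxyquinone; no stereocentre.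

**Step 2**
Reactants: 4 (4-methylpent-3-en-1-ol)
Product: 5, 4-methylpent-3-enal
Conditions: Dess–Martin periodinane, NaHCO3, CH2Cl2, 0 °C; filter, concentrate cold, use at once as a THF solution
Reagents that add atoms: none
Why: Dess–Martin oxidation under buffered, near-neutral conditions gives the β,γ-unsaturated aldehyde without isomerisation to the conjugated enal; no stereocentre.

**Step 3 (key step)**
Reactants: 3 (naphthazarin); 5 (4-methylpent-3-enal, 3 equiv)
Product: 7, (±)-5,8-dihydroxy-2-(1-hydroxy-4-methylpent-3-en-1-yl)naphthalene-1,4-dione (racemic alkannin/shikonin), formed via leuconaphthazarin 6 (5,8-dihydroxy-2,3-dihydronaphthalene-1,4-dione), generated in situ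
Conditions: Na2S2O4 (2 equiv), 1 M NaOH, THF–MeOH–H2O, Ar, 0 °C (3 → 6); 5 added slowly, −5 to 0 °C, 1–2 h; then air, 0 °C; AcOH to pH 5; subdued light
Reagents that add atoms: none
Why: Proposed new method: a Marschalk-type reductive aldol applied to naphthazarin and a β,γ-unsaturated aldehyde, in which dithionite (which only delivers electrons) reduces 3 to the non-aromatic diketone 6 and the phenoxide-assisted enolate of 6 attacks aldehyde 5 through C2, so 5 supplies all six side-chain carbons and the carbinol oxygen. At ≤0 °C, β-elimination of hydroxide (the path to the deoxy product) is slow, and air re-oxidation of the aldolate (O2 only removes two hydrogens) restores the quinone with the OH retained. Because naphthazarin tautomers interconvert, all four C–H positions lead to the same product, so only mono-selectivity is needed, and the C1′ stereocentre forms as the racemate. The closest known reaction is the low-temperature Marschalk hydroxyalkylation of leucoquinizarin with aliphatic aldehydes.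

**Step 4**
Reactants: 7 (racemic carbinol); 8 (isobutyric anhydride, 0.55 equiv)
Product: 9, (S)-1-(5,8-dihydroxy-1,4-dioxo-1,4-dihydronaphthalen-2-yl)-4-methylpent-3-en-1-yl 2-methylpropanoate (isobutyryl alkannin)
Conditions: (S)-BTM (5–10 mol %), 2,6-lutidine (0.6 equiv), Na2SO4, CHCl3, −20 → 0 °C, dark; stop at about 45% conversion (chiral HPLC); silica separation from unreacted (R)-7
Reagents that add atoms: isobutyric anhydride (8), CC(C)C(=O)OC(=O)C(C)C
Why: Birman-type catalytic enantioselective acyl transfer (kinetic resolution), in which the N-isobutyryl isothiouronium of (S)-BTM recognises the π-system on the carbinol carbon (priority pattern OH > π-group > CH2R, as in 1-arylalkanols) and esterifies only (S)-7 without touching the stereocentre, while the chelated peri-phenols stay free (as in DCC/DMAP esterifications of shikonin) and 2,6-lutidine scavenges the acid without deprotonating them; the theoretical maximum yield is 50%.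

## Compound list

1 | 1,4-dimethoxybenzene | COc1ccc(OC)cc1 | starting material
2 | maleic anhydride | O=C1OC(=O)C=C1 | starting material
3 | naphthazarin (5,8-dihydroxynaphthalene-1,4-dione) | O=C1C=CC(=O)c2c(O)ccc(O)c12 | intermediate
4 | 4-methylpent-3-en-1-ol | CC(C)=CCCO | starting material
5 | 4-methylpent-3-enal | CC(C)=CCC=O | intermediate
6 | leuconaphthazarin (5,8-dihydroxy-2,3-dihydronaphthalene-1,4-dione) | O=C1CCC(=O)c2c(O)ccc(O)c12 | intermediate (in situ, not isolated)
7 | (±)-5,8-dihydroxy-2-(1-hydroxy-4-methylpent-3-en-1-yl)naphthalene-1,4-dione | CC(C)=CCC(O)C1=CC(=O)c2c(O)ccc(O)c2C1=O | intermediate (racemate)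
8 | isobutyric anhydride | CC(C)C(=O)OC(=O)C(C)C | starting material
9 | isobutyryl alkannin, (S) at C1′ | CC(C)=CC[C@H](OC(=O)C(C)C)C1=CC(=O)c2c(O)ccc(O)c2C1=O | target

## Summary

Total step count: 4.
Longest linear sequence: 3 steps (1 → 3 → 7 → 9).

Steps most likely to fail:

1. **Step 3.** Risks are dehydration to the deoxy product 2-(4-methylpent-3-enyl)naphthazarin, bis-adducts, and base-induced isomerisation or self-aldol of 5. Fallback: move the C2–C1′ bond formation to a protected core with a stereospecific 1,2-metallate shift.
   - Convert 3 to 1,4,5,8-tetramethoxynaphthalene (Na2S2O4; Me2SO4, NaOH), then desymmetrise by monobromination (NBS), Br/Li exchange and borylation to the 2-Bpin derivative.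
   - Run lithiation–borylation with the (+)-sparteine-lithiated N,N-diisopropylcarbamate of 4, then H2O2/NaOH, to give the (S)-carbinol directly.
   - Isobutyrylate, then demethylate oxidatively with CAN and AgO/HNO3.
   - This also removes the need for the resolution in Step 4.

2. **Step 4.** Risks are a low selectivity factor, because the recognition element is a quinone and not a simple aryl group, and competing phenol acylation. Fallback: replace the kinetic resolution with a physical one. Separate rac-7 into alkannin and shikonin by preparative chiral-phase HPLC (cellulose carbamate phase), then esterify the (S)-carbinol non-selectively with isobutyric acid, DCC and DMAP.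

3. **Step 1.** The melt gives low, variable yields and tar. Fallback: use 2,3-dichloromaleic anhydride to make 2,3-dichloronaphthazarin, which is the higher-yielding Friedel–Crafts. SnCl2/HCl reduction of that compound gives leuconaphthazarin 6 directly, and 6 enters Step 3 in degassed base.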